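The runs were generated by integration for an exercise.

The question was how much isomer of the product the east flask would hold at four times, two of them beyond its last reading at 15.0 h.

| flask | substrate | remark | time |
|---|---|---|---|
| east | 0.083 M | the very flask that is asked about, followed so far |  |
| north-west | 0.042 M | run made earlier |  |
| flask | 0.083 M |  | 30 h |

* amount of isomer of the product in percent of the substrate charged, at 3.0 h, 10 h, 20 h and 30 h

- east (time / h: isomer of the product / %, target / %): 1.33: 7.1, 10.2; 2.00: 7.4, 12.7; 3.00: 8.3, 17.6; 4.00: 14.1, 19.9; 6.00: 17.2, 19.3; 10.0: 25.6, 15.2; 15.0: 33.7, 11.5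
- north-west (time / h: isomer of the product / %, target / %): 1.50: 6.6, 11.5; 5.00: 18.9, 19.7; 8.00: 29.0, 19.6; 12.0: 36.8, 15.0; 20.0: 53.7, 9.2; 25.0: 58.3, 4.1; 30.0: 60.7, 4.9

(each reading ± 1 percentage point)

The early answers lay in the east readings, 8.3 % at 3.00 h and 25.6 % at 10.0 h, but the later two needed a rule. In both runs the target peaked and fell while the isomer kept climbing, so I took the target as the isomer's main feed. Between 10.0 h and 15.0 h, east gained isomer at 0.121 h⁻¹ of the mean target reading. I call this κ, the drain constant: isomer gained per hour per percent of target read, all its forms counted. It is an apparent pseudo-first-order constant.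

The east target fell from 19.3 % at 6.00 h to 11.5 % at 15.0 h, a decay of 0.0575 h⁻¹. Carried forward, that put it at 4.85 % by 30 h. Summing κ times this falling target gave me 39.8 % at 20 h and 47.7 % at 30 h.

The forecast, built on a stretch of the clock between the runs because “Percent conversion is slower at the higher loading”, gave 10 %, 25 %, 41 % and 52 %. Its last value was higher than mine.

The flask gave 10.8 %, 25.7 %, 40.7 % and 48.7 %.

    target ⇌ isomer of the product (k = 0.00342 min⁻¹)
    substrate + target ⇌ idle adduct, settled at all times (K = 169 L mol⁻¹)
    2 substrate → self-condensation product (k = 0.0395 L mol⁻¹ min⁻¹)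
    substrate ⇌ target (K = 1.08, k = 0.00210 min⁻¹)
    target → over-reaction product (k = 6.14 × 10⁻⁵ min⁻¹)
    substrate ⇌ isomer of the product (K = 68.0, k = 0.00110 min⁻¹)

At 30.0 h the flask held 3.76 % of target. Put to the north-west run, κ from east times that run's target readings from 20.0 h to 30.0 h gave 6.8 percentage points of isomer, and the north-west run gained 7 points.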